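Read the leftover first: at 1.00 h the eta flask still has 66.0% of its charge not turned to target, the beta flask 81.0%.

in all of them: free catalyst 1 mol%

| run | substrate | remark | time |
|---|---|---|---|
| eta | 0.33 M | run made earlier |  |
| beta | 0.17 M | run made earlier |  |
| Saturday's | 0.33 M | a closed flask charged with all of it at once and left for 12 h | 12 h |
| Thursday's | 0.33 M (fed, over 9.60 h) | all but substrate at the start; substrate goes in evenly over 9.60 h, the run ends at 12 h | 12 h |
| Monday's | 0.33 M | a single well-mixed tank run continuously and read at steady state, 12 h in it on average |  |

| eta: time / h | eta: target / % | beta: time / h | beta: target / % |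
|---|---|---|---|
| 0.417 | 19 | 0.500 | 12 |
| 1.00 | 34 | 1.00 | 19 |
| 2.00 | 58 | 1.50 | 24 |
| 3.00 | 68 | 2.00 | 37 |
| 4.00 | 72 | 2.50 | 40 |
| 6.00 | 81 | 3.00 | 48 |
| 8.00 | 85 | 4.00 | 55 |

(readings scatter by 2 percentage points)

- the stated concentrations are those of everything mixed, before any reaction; amounts are the same in each set-up
- the feed brings no volume worth counting
- the earlier runs were made in a closed, stirred flask

- the set-up with the highest amount of target at the outlet or at the end, in percent of the substrate put in ("none" if the first two lie within 2 percentage points) (Saturday's / Thursday's / Monday's / none)
- amount of target at the outlet or at the end, in percent of the substrate put in, Saturday's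
- amount of target at the outlet or at the end, in percent of the substrate put in, Thursday's
- amount of target at the outlet or at the end, in percent of the substrate put in, Monday's

Take logarithms of those leftovers. Their ratio, 1.97, reads close to the ratio of catalyst concentrations, 1.94, so treat substrate as pseudo-first-order, with free catalyst concentration setting the clock. Define H as the substrate half-life, the time in which substrate halves at the charged catalyst concentration: in eta, H reads 1.67 h. Beta, with less catalyst at the same 1 mol% loading, reads 3.29 h. Don't touch the 0.33 M charge or the 1 mol% loading on the next three flasks: eta's H belongs to that charge and loading.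

Eta's 85% at 8.00 h lies below the 96.4% that H gives. Assume the catalyst lasts, and call the ratio Y, the share of reacted substrate ending as target: 88.2%.

Expect this on return. Saturday's flask runs 7.19 half-lives and reaches 87.6%. Thursday's flask has 2.40 h after its feed and keeps 9.08% of its substrate unreacted, which gives 80.2%. Monday's tank keeps 16.7% and gives 73.5%.

The forecast, on “the catalyst dying bimolecularly”, differs from this reckoning, mainly on Thursday's flask, with 91%, 60% and 71%, and also names Saturday's best.

The flasks give 85.8%, 79.9% and 73.3%, so Saturday's is best.

    free catalyst + other conformer → free catalyst + isomer of the product (k = 57.0 /M/h)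
    substrate ⇌ other conformer (K = 1.60, k = 0.0850 /h)
    free catalyst + other conformer → spent catalyst (k = 0.0790 /M/h)
    substrate + free catalyst → free catalyst + target (k = 130 /M/h)

Set H, 1.67 h, beside 8.2 h, the forward half-life of substrate into other conformer: in Saturday's flask, the way to target runs faster, by a factor of 4.91. With the way back not counted, that is a split of 83.1% toward target, and Saturday's flask ends at 85.8%. In Monday's tank, with 12 h on average, the two half-lives together, the way back again not counted, reckon to 0.0472 M of substrate, and the tank holds 0.0476 M.

Readings and results are calculated from invented constants; the scatter is artificial.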